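The starting material is the first thing to watch in each of these flasks, and the three new ones are charged and asked about as follows.

| flask | starting material | solid reagent | temperature | remark | time |
|---|---|---|---|---|---|
| Monday's | 0.50 M | 2 equiv | 20 °C | run made earlier |  |
| Saturday's | 0.50 M | 3 equiv | 55 °C | run made earlier |  |
| Thursday's | 0.25 M | 4 equiv | 20 °C | run made earlier |  |
| green | 0.50 M | 4.00 equiv | 25 °C |  | 12 min |
| grey | 0.50 M | 4.00 equiv | 55 °C |  | 12 min |
| violet | 0.50 M | 4.00 equiv | 85 °C |  | 12 min |

- Monday's (time / min: product / %, starting material / %): 1.00: 1.2, 61.4; 2.00: 1.9, 38.3; 4.00: 6.8, 13.8; 8.00: 14.4, 2.1; 15.0: 24.8, 0.2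
- Saturday's (time / min: product / %, starting material / %): 0.667: 46.2, 0.6; 1.33: 49.1, 0; 2.00: 47.9, 0.7; 2.50: 48.3, 0.2; 3.00: 48.6, 0
- Thursday's (time / min: product / %, starting material / %): 3.00: 4.4, 22.7; 6.00: 11.4, 5.9; 8.00: 14.1, 1.5; 12.0: 20.4, 1.4; 15.0: 24.4, 0.6

(each reading ± 0.5 percentage points)

- solid, in amounts per volume of the solution: solid reagent
- steps under discussion: solid reagent <-> partner; starting material -> intermediate A; intermediate A <-> intermediate B; intermediate A <-> product
- at the start none of the solid reagent is in solution

- the flask that comes out highest in amount of product, in percent of the starting material charged, or "all alike" when all lie within 1.5 percentage points (green / grey / violet / all alike)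
- product at the end, in percent of the starting material charged, green
- product at the end, in percent of the starting material charged, grey
- product at the end, in percent of the starting material charged, violet

The readings of Monday's run fit a first-order fall of the starting material with a constant of about 0.484 /min, and those of Thursday's run, at half the [starting material], give about 0.449 /min. In the first minutes of Monday's run the flask reads 13.8% starting material and 6.8% product by 4.00 min, so 79.4% of the charge is taken to sit unread in the intermediates, and the product is reckoned to trail by a lag of about 2.07 min, the mean life of the starting material from that reading.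

In the middle the product climbs slowly, to 24.8% at 15.0 min in Monday's run and 24.4% in Thursday's. The end stands in Saturday's run at 55 °C, whose later readings lie flat around 48.5%, a plateau read here as a ceiling under thermodynamic control.

Joining the two ends, and taking that ceiling for Monday's run too, gives 0.0554 /min for the climb constant, the logarithm of ceiling over remaining gap divided by the time since the lag. Saturday's 0.6% of starting material at 0.667 min, a rough reading so near its scatter, gives 7.67 /min, and on the assumption that the climb speeds up as the fall of the starting material does, spreading that rise evenly over the degrees gives green a factor of 1.48. This reckoning therefore puts green at 28.2% and grey on its ceiling; one ceiling shows no slope with temperature, so violet is set there too, tied with grey.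

The forecast gave green 33%, grey 48.5% and violet 54%, named violet highest and held that “The equilibrium therefore rises gently with temperature”, whereas the reckoning here gives green less and assumes no slope.

The flasks give green 36.7%, grey 48.2% and violet 39.3%, so grey comes highest.

    solid reagent ⇌ partner, rate k1*(cs1 - [partner]) while solid is left; crystals form when [partner] > cs1 (solubility = 0.310 M, k = 0.0146 /min)
    starting material → intermediate A (k = 0.798 /min, Ea = 72.0 kJ/mol)
    intermediate A ⇌ intermediate B (K = 0.550, k = 1.01 /min, Ea = 88.0 kJ/mol, ΔH = −69.0 kJ/mol)
    intermediate A ⇌ product (K = 1.57, k = 0.0950 /min, Ea = 92.0 kJ/mol, ΔH = −13.0 kJ/mol)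
    (constants at 25 °C)

Violet, still 39.3% at 120 min, stands below the ceiling read from Saturday's run, and green stands above the reckoned figure. Green's result, put through the same curve with green's own 50.3% at 120 min as the ceiling, gives a climb constant of 0.123 /min, against Monday's 0.0554 /min and the 0.0820 /min reckoned for green. With that constant and ceiling the curve gives 8.99% for the same green flask read at 3.0 min, and that reading holds 10.7% product.

Readings and results were computed with made-up constants.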